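**Numbering of the target used below:** C1 = C(Br)(CH2Cl), C2 = CHCl, C3 = CH2, C4 = CHCl, C5 = C(CH3)(CH=CHCl), C6 = CH2; configuration (1R,2R,4S,5S), vinyl chloride E.

## Retrosynthetic overview

1. Enabling feature: quaternary ring carbon C5 (methyl plus the exocyclic vinyl carbon) sits next to ring C4–Cl, and that chlorine is cis to the vinyl carbon. This is the retron of an α-quaternary β-chloro aldehyde, so the cyclohexane can arise from a 2-methylcyclohept-2-en-1-ol by a chloronium-triggered semipinacol ring contraction that extrudes the carbinol carbon as CHO.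
2. Endgame after the contraction: CHO → (E)-CH=CHCl (Takai olefination), then tertiary C1–OSiEt3 → C1–Br with retention through the neighbouring CH2Cl chlorine.
3. The cycloheptenol comes from ring-closing metathesis of an acyclic dienone, followed by CBS reduction.
4. The dienone comes from a Cornforth-controlled aldol of the 3-methylbut-3-en-2-one enolate with (R)-1,3-dichlorohex-5-en-2-one, which sets C1(O) and C2(Cl). The ketone comes from pent-4-enal by organocatalytic α-chlorination and chloromethyllithium homologation.
5. Ring order: cycloheptene (metathesis) → cyclohexane (ring contraction); no other ring is made.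

Key step: step 7

Assumption: the two commercial chiral catalysts (steps 1 and 6) follow their usual induction models; in each case the catalyst enantiomer is the one that gives the configuration drawn.

## Route

Step 1
Reactants: 1 pent-4-enal
Product: 2 (2R)-2-chloropent-4-enal
Conditions: NCS, trans-2,5-diphenylpyrrolidine (10 mol %, enantiomer that gives 2R), CH2Cl2, 0 °C → rt; used crude
Reagents that add atoms: N-chlorosuccinimide, O=C1CCC(=O)N1Cl
Why: Organocatalytic (enamine) α-chlorination of an aldehyde, in which the C2-symmetric pyrrolidine shields one enamine face and should set the C–Cl centre that becomes C2 of the target.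

Step 2
Reactants: 2 (2R)-2-chloropent-4-enal
Product: 3 (3R)-1,3-dichlorohex-5-en-2-ol (both C2 epimers)
Conditions: ICH2Cl, MeLi·LiBr, THF, −78 °C; AcOH quench at −78 °C
Reagents that add atoms: chloroiodomethane, ClCI
Why: Carbenoid (chloromethyllithium) addition to the aldehyde with a cold acidic quench, so that the alkoxide does not close to an epoxide, brings in the future CH2Cl carbon; the new carbinol centre is oxidised away in step 3.

Step 3
Reactants: 3 (3R)-1,3-dichlorohex-5-en-2-ol
Product: 4 (3R)-1,3-dichlorohex-5-en-2-one
Conditions: Dess–Martin periodinane, CH2Cl2, 0 °C → rt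
Reagents that add atoms: none
Why: Dess–Martin oxidation under near-neutral conditions should give the α,α'-dichloro ketone without enolising the C3 stereocentre.

Step 4
Reactants: 4 (3R)-1,3-dichlorohex-5-en-2-one; 5 3-methylbut-3-en-2-one
Product: 8 (5R,6R)-6-chloro-5-(chloromethyl)-2-methyl-5-[(triethylsilyl)oxy]nona-1,8-dien-3-one, via lithium dienolate 6 (not isolated), via lithium aldolate 7 (not isolated)
Conditions: 5, LDA, THF, −78 °C; then 4, −78 °C; then TESOTf, −78 → −40 °C
Reagents that add atoms: triethylsilyl trifluoromethanesulfonate, CC[Si](CC)(CC)OS(=O)(=O)C(F)(F)F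
Why: Aldol addition of the kinetic lithium dienolate to the α-chloro ketone under Cornforth/polar Felkin–Anh control (C–Cl anti to the incoming carbon, attack past H) should set the tertiary carbinol centre with O and Cl anti in the zigzag chain (cis in the later ring), and the cold aldolate is silylated before it can revert or close to an epoxide.

Step 5
Reactants: 8 (5R,6R)-6-chloro-5-(chloromethyl)-2-methyl-5-[(triethylsilyl)oxy]nona-1,8-dien-3-one
Product: 9 (5R,6R)-5-chloro-6-(chloromethyl)-2-methyl-6-[(triethylsilyl)oxy]cyclohept-2-en-1-one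
Conditions: Grubbs II catalyst (5 mol %), CH2Cl2, 40 °C
Reagents that add atoms: none
Why: Ring-closing metathesis between the isopropenyl ketone and the terminal vinyl group closes the seven-membered trisubstituted enone with loss of ethene, helped by the fully substituted C5 of the chain (gem-disubstituent effect).

Step 6
Reactants: 9 (5R,6R)-5-chloro-6-(chloromethyl)-2-methyl-6-[(triethylsilyl)oxy]cyclohept-2-en-1-one
Product: 10 (1S,5R,6R)-5-chloro-6-(chloromethyl)-2-methyl-6-[(triethylsilyl)oxy]cyclohept-2-en-1-ol
Conditions: (R)-Me-CBS oxazaborolidine (20 mol %), BH3·THF, THF, −40 °C; MeOH quench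
Reagents that add atoms: none
Why: CBS reduction with catalyst-controlled 1,2-hydride delivery (the 2-methylalkenyl arm as the large group) should set C1 as S, which places the hydroxyl trans to the 6-silyloxy group and pseudo-equatorial in the chair needed for step 7.

Step 7
Reactants: 10 (1S,5R,6R)-5-chloro-6-(chloromethyl)-2-methyl-6-[(triethylsilyl)oxy]cyclohept-2-en-1-ol
Product: 12 (1S,2S,4R,5R)-2,4-dichloro-5-(chloromethyl)-1-methyl-5-[(triethylsilyl)oxy]cyclohexane-1-carbaldehyde, via chloronium ion 11 (not isolated)
Conditions: NCS (1.1 equiv), HFIP/CH2Cl2 (1:4), −40 → 0 °C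
Reagents that add atoms: N-chlorosuccinimide, O=C1CCC(=O)N1Cl
Why: Proposed new method: (numbering of 10) HFIP-activated NCS should form chloronium ion 11 on the face of C2=C3 anti to the two allylic ring bonds that stand perpendicular to the π plane (C1–C7 and C4–C5) in the chair with 5-Cl and 6-CH2Cl equatorial; the C1–C7 bond, antiperiplanar to the breaking C2–Cl+ bond and pushed by the hydroxyl lone pair, then migrates to C2, so that C1 leaves the ring as CHO and the cycloheptene contracts to the cyclohexane. The closest known reaction types are the halonium-induced semipinacol rearrangement of allylic alcohols to α-quaternary β-halo carbonyl compounds and the Lewis-acid semipinacol ring contraction of cyclic 2,3-epoxy alcohols; new here is the ring-contracting use on an endocyclic secondary cycloheptenol with a chlorine electrophile. The six-membered ring is closed by a suprafacial 1,2-alkyl shift (ring contraction by C–C migration, not an end-to-end cyclisation). Both new stereocentres come from anti addition across the former alkene: Cl at C3 and the migrating carbon at C2 enter from opposite faces, so Cl ends cis to CHO, and the pair of faces used is fixed by the C5 and C6 stereocentres through the ring conformation (the C1 stereocentre is destroyed). The step needs ring-carbon migration to win over hydride shift, epoxide formation and transannular ether formation, and this is secured because in the reactive chair the C1–H bond is syn to the chloronium ion, the C1–O bond lies in the alkene plane and the 6-silyloxy oxygen sits on the chloronium face, so only the ring bond is anti.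

Step 8
Reactants: 12 (1S,2S,4R,5R)-2,4-dichloro-5-(chloromethyl)-1-methyl-5-[(triethylsilyl)oxy]cyclohexane-1-carbaldehyde
Product: 13 triethyl{[(1R,2R,4S,5S)-2,4-dichloro-1-(chloromethyl)-5-[(E)-2-chloroethenyl]-5-methylcyclohexyl]oxy}silane
Conditions: CrCl2 (6 equiv), CHCl3, THF, 65 °C
Reagents that add atoms: chloroform, ClC(Cl)Cl
Why: Takai olefination, in which the gem-dichromium carbenoid from CHCl3 adds to the aldehyde and eliminates to the (E)-chloroalkene, while the unactivated alkyl chlorides and the silyl ether are inert to Cr(II).

Step 9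
Reactants: 13 triethyl{[(1R,2R,4S,5S)-2,4-dichloro-1-(chloromethyl)-5-[(E)-2-chloroethenyl]-5-methylcyclohexyl]oxy}silane
Product: 15 (1R,2R,4S,5S)-1-bromo-2,4-dichloro-1-(chloromethyl)-5-[(E)-2-chloroethenyl]-5-methylcyclohexane, via spiro chloronium ion 14 (not isolated)
Conditions: BBr3, CH2Cl2, −78 → −20 °C; H2O
Reagents that add atoms: boron tribromide, BrB(Br)Br
Why: Direct conversion of a silyl ether into a bromide with BBr3, in which the axial tertiary C–O bond should ionise with help from the antiperiplanar CH2Cl chlorine (chloronium ion 14) and bromide should open 14 at the tertiary carbon from the face the oxygen left (double inversion, net retention), while the cis C2–Cl is gauche and cannot participate.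

## Compound list

1 | pent-4-enal | C=CCCC=O | starting material
2 | (2R)-2-chloropent-4-enal | O=C[C@H](Cl)CC=C | intermediate
3 | (3R)-1,3-dichlorohex-5-en-2-ol (both C2 epimers) | OC(CCl)[C@H](Cl)CC=C | intermediate
4 | (3R)-1,3-dichlorohex-5-en-2-one | ClCC(=O)[C@H](Cl)CC=C | intermediate
5 | 3-methylbut-3-en-2-one | CC(=O)C(C)=C | starting material
6 | lithium 3-methylbuta-1,3-dien-2-olate (kinetic dienolate of 5) | [Li]OC(=C)C(C)=C | intermediate
7 | lithium (5R,6R)-6-chloro-5-(chloromethyl)-2-methyl-3-oxonona-1,8-dien-5-olate (aldolate) | C=C(C)C(=O)C[C@@](O[Li])(CCl)[C@H](Cl)CC=C | intermediate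
8 | (5R,6R)-6-chloro-5-(chloromethyl)-2-methyl-5-[(triethylsilyl)oxy]nona-1,8-dien-3-one | C=C(C)C(=O)C[C@@](O[Si](CC)(CC)CC)(CCl)[C@H](Cl)CC=C | intermediate
9 | (5R,6R)-5-chloro-6-(chloromethyl)-2-methyl-6-[(triethylsilyl)oxy]cyclohept-2-en-1-one | O=C1C[C@@](O[Si](CC)(CC)CC)(CCl)[C@H](Cl)CC=C1C | intermediate
10 | (1S,5R,6R)-5-chloro-6-(chloromethyl)-2-methyl-6-[(triethylsilyl)oxy]cyclohept-2-en-1-ol (OH trans to 5-Cl and 6-OSiEt3) | O[C@H]1C[C@@](O[Si](CC)(CC)CC)(CCl)[C@H](Cl)CC=C1C | intermediate
11 | C2,C3-bridged chloronium ion of 10 (Cl on the face cis to 5-Cl and 6-OSiEt3, trans to 1-OH) | O[C@H]1C[C@@](O[Si](CC)(CC)CC)(CCl)[C@H](Cl)C[C@@H]2[Cl+][C@]12C | intermediate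
12 | (1S,2S,4R,5R)-2,4-dichloro-5-(chloromethyl)-1-methyl-5-[(triethylsilyl)oxy]cyclohexane-1-carbaldehyde (CHO, 2-Cl, 4-Cl and OSiEt3 all cis) | C[C@@]1(C=O)C[C@@](O[Si](CC)(CC)CC)(CCl)[C@H](Cl)C[C@@H]1Cl | intermediate
13 | triethyl{[(1R,2R,4S,5S)-2,4-dichloro-1-(chloromethyl)-5-[(E)-2-chloroethenyl]-5-methylcyclohexyl]oxy}silane | C[C@@]1(/C=C/Cl)C[C@@](O[Si](CC)(CC)CC)(CCl)[C@H](Cl)C[C@@H]1Cl | intermediate
14 | chloronium ion from 13 (Cl+ bridging C1 and its exocyclic CH2, spiro at C1, Cl on the face trans to the departed oxygen) | C[C@@]1(/C=C/Cl)C[C@]2(C[Cl+]2)[C@H](Cl)C[C@@H]1Cl | intermediate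
15 | (1R,2R,4S,5S)-1-bromo-2,4-dichloro-1-(chloromethyl)-5-[(E)-2-chloroethenyl]-5-methylcyclohexane | C[C@@]1(/C=C/Cl)C[C@@](Br)(CCl)[C@H](Cl)C[C@@H]1Cl | target

## Step count and risks

Total steps: 9. Longest linear sequence: 9 steps (from pent-4-enal 1; 3-methylbut-3-en-2-one 5 enters in step 4).

**Step 7 (proposed new method).** What may go wrong: the chloronium ion may form on the other alkene face, or react through a ring conformation in which the ring bond is not antiperiplanar. This would lead to hydride shift to a chloro ketone, allylic chlorination, or the diastereomeric aldehyde. Fallback with known chemistry, setting out from 9 and returning at 12: reduction of 9 with the (S)-CBS catalyst should give the C1-epimeric allylic alcohol F1. Hydroxyl-directed epoxidation (VO(acac)2, t-BuOOH) should give the syn 2,3-epoxy alcohol F2. Lewis-acid semipinacol rearrangement of this epoxy alcohol (BF3·OEt2 or MABR, CH2Cl2, −78 °C), in which the ring bond anti to the tertiary C–O bond migrates, should give the ring-contracted β-hydroxy aldehyde F3 with OH cis to CHO. Stereoretentive deoxychlorination of the secondary alcohol (SOCl2, then catalytic TiCl4; front-side collapse of the chlorosulfite) should then give 12.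

**Step 9.** What may go wrong: ionisation of the doubly β-chlorinated tertiary centre may be slower than elimination, bromide may open the chloronium ion at the CH2 carbon (halogen-swapped isomer), or facial control may be lost through an open cation. Fallback, setting out from 13 and returning at 15, with a radical instead of an ionic C–Br bond formation: desilylation (HF·pyridine) should give the tertiary alcohol F4. Syn-dehydration with Burgess reagent should give the chloromethylidene alkene F5 together with its endocyclic isomer F6; only the CH2Cl and C6 hydrogens are syn to the axial hydroxyl, and the C2 hydrogen is anti. Markovnikov hydrogen-atom-transfer hydrobromination of either alkene (Co(acac)2 cat., t-BuOOH, Et3SiH, TsBr) goes through the same tertiary C1 radical and should give 15. Radical bromine transfer is expected to favour the less hindered face, so the C1 epimer may predominate and would have to be separated.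

**Step 4.** What may go wrong: proton transfer from the acidic α-chloro ketone to the basic dienolate, closure of the aldolate to an epoxide, or retro-aldol before silylation; the facial control by the α-chlorine may also be incomplete. Fallback, setting out from 4 and returning at 8, through a non-basic ester aldol and a later ketone synthesis: Mukaiyama aldol of 4 with 1-ethoxy-1-(trimethylsilyloxy)ethene (BF3·OEt2, CH2Cl2, −78 °C, same Cornforth sense) should give the hydroxy ester F7. Silylation (TESOTf, 2,6-lutidine) should give the silyl ether F8. Amidation with MeNH(OMe)·HCl / i-PrMgCl should give the Weinreb amide F9, and isopropenylmagnesium bromide should convert it into 8.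

## Further compounds

F1 | step 7 | (1R,5R,6R)-5-chloro-6-(chloromethyl)-2-methyl-6-[(triethylsilyl)oxy]cyclohept-2-en-1-ol (C1 epimer of 10) | O[C@@H]1C[C@@](O[Si](CC)(CC)CC)(CCl)[C@H](Cl)CC=C1C
F2 | step 7 | 2,3-epoxide of F1 with the epoxide oxygen cis to the 1-OH (and cis to 5-Cl and 6-OSiEt3) | O[C@@H]1C[C@@](O[Si](CC)(CC)CC)(CCl)[C@H](Cl)C[C@@H]2O[C@]12C
F3 | step 7 | (1R,2S,4R,5R)-4-chloro-5-(chloromethyl)-2-hydroxy-1-methyl-5-[(triethylsilyl)oxy]cyclohexane-1-carbaldehyde (OH cis to CHO) | C[C@@]1(C=O)C[C@@](O[Si](CC)(CC)CC)(CCl)[C@H](Cl)C[C@@H]1O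
F4 | step 9 | (1R,2R,4S,5S)-2,4-dichloro-1-(chloromethyl)-5-[(E)-2-chloroethenyl]-5-methylcyclohexan-1-ol | C[C@@]1(/C=C/Cl)C[C@@](O)(CCl)[C@H](Cl)C[C@@H]1Cl
F5 | step 9 | 2,4-dichloro-1-(chloromethylidene)-5-[(E)-2-chloroethenyl]-5-methylcyclohexane, ring stereocentres as in 13, exocyclic alkene geometry not fixed | C[C@@]1(/C=C/Cl)CC(=CCl)[C@H](Cl)C[C@@H]1Cl
F6 | step 9 | 4,6-dichloro-1-(chloromethyl)-3-[(E)-2-chloroethenyl]-3-methylcyclohex-1-ene, ring stereocentres as in 13 (endocyclic isomer of F5) | C[C@@]1(/C=C/Cl)C=C(CCl)[C@H](Cl)C[C@@H]1Cl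
F7 | step 4 | ethyl (3R,4R)-4-chloro-3-(chloromethyl)-3-hydroxyhept-6-enoate | CCOC(=O)C[C@@](O)(CCl)[C@H](Cl)CC=C
F8 | step 4 | ethyl (3R,4R)-4-chloro-3-(chloromethyl)-3-[(triethylsilyl)oxy]hept-6-enoate | CCOC(=O)C[C@@](O[Si](CC)(CC)CC)(CCl)[C@H](Cl)CC=C
F9 | step 4 | (3R,4R)-4-chloro-3-(chloromethyl)-N-methoxy-N-methyl-3-[(triethylsilyl)oxy]hept-6-enamide | CON(C)C(=O)C[C@@](O[Si](CC)(CC)CC)(CCl)[C@H](Cl)CC=C
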